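E cannot enter solution faster than 0.0442 M h⁻¹, its dissolution coefficient times its solubility, the rate it reaches with no G dissolved.

    G ⇌ J (K1 = 1.3, k1 = 0.36 h⁻¹, Ea1 = 84.0 kJ mol⁻¹, ΔH1 = −36.0 kJ mol⁻¹)
    X + J → X.J (k2 = 0.068 M⁻¹ h⁻¹, Ea2 = 69.0 kJ mol⁻¹)
    E ⇌ G, rate k3*(cs3 - [G]) while solid is left; crystals form when [G] > cs3 (cs3 = 0.26 M, k3 = 0.17 h⁻¹)
    G + J → G.J (k4 = 0.061 M⁻¹ h⁻¹, Ea4 = 79.0 kJ mol⁻¹)
    (constants at 25 °C)

| flask | E | X | temperature | time |
|---|---|---|---|---|
| Sunday's | 0.88 M | 3.00 equiv | 25 °C | 25 h |
| Wednesday's | 0.88 M | 3.00 equiv | 85 °C | 25 h |
| Tuesday's | 0.88 M | 3.00 equiv | −5 °C | 25 h |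
| Monday's | 0.88 M | 3.00 equiv | 55 °C | 25 h |

- the flask that comes out highest in amount of X.J, in percent of the E charged, or "all alike" when all lie within 1.5 percentage points (Sunday's / Wednesday's / Tuesday's / Monday's / all alike)
- X.J at the end, in percent of the E charged, Sunday's
- X.J at the end, in percent of the E charged, Wednesday's
- X.J at the end, in percent of the E charged, Tuesday's
- X.J at the end, in percent of the E charged, Monday's

- percent here means E units held: one G.J counts as two
- E is a solid; its amount is given per volume of the solution
- all constants are for 25 °C and move with temperature by the activation energies and enthalpies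
- at the start none of E is in solution
- what has only dissolved of E counts as not reacted

**The ladder.** I follow one molecule through Wednesday's flask at 85 °C, where X starts at 2.64 M. On the top rung, J returns to G at 921 h⁻¹, faster than X catches it at 19.0 h⁻¹. So G and J form a pre-equilibrium, with J at 0.114 times G.

On the next rung, G drains into X.J at that constant times the catch rate, 2.17 h⁻¹, which is faster than the dissolution coefficient of 0.17 h⁻¹. So dissolved G stays near 0.0189 M, and dissolution is the rate-limiting step. On the bottom rung, the feed of 0.0410 M h⁻¹ passes the charge of 0.88 M in 21.5 h, which is shorter than the 25 h allowed.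

**The fork.** Each J that does not return to G meets either X or G. The two constants stand at a ratio of 1.76 in Wednesday's flask, so with the [G] above and X at its starting level I get 0.0126. This is the leak, the G.J made for each X.J made, or the constant of G + J times [G] over the constant of X + J times [X]. Each G.J holds two E units, so I expect 97.5 % X.J in Wednesday's flask.

**Cooler flasks.** In Sunday's flask at 25 °C, J returns to G at 0.277 h⁻¹ and X catches it at 0.180 h⁻¹, so I do not treat G and J as a pre-equilibrium there. G then drains into X.J at its constant for G to J times the share of J that X catches, 0.142 h⁻¹, which is 0.835 times the dissolution coefficient, against 12.8 times in Wednesday's, so I expect a lower yield in Sunday's flask. In Tuesday's flask at −5 °C, the constant for G to J is 0.00813 h⁻¹, and times 25 h it comes to 0.203, so I put Tuesday's last. I place Monday's between Wednesday's and Sunday's, and my reckoning goes no further.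

**The forecast.** It names Wednesday's highest, with 96 % there, 84 % for Monday's, 45 % for Sunday's and 0.3 % for Tuesday's. Its grounds include “X trapping J fast enough to keep G low”. For Wednesday's it stands slightly below my figure.

**The result.** The simulation puts Wednesday's highest, with 96.6 %, then Monday's 87.1 %, Sunday's 38.5 % and Tuesday's 0.347 %. The forecast for Sunday's is 6.5 percentage points too high.

**The neighbour.** Wednesday's flask ends with G.J at 3.34 % and X at 67.8 % of its charge. A neighbour charged with 1.20 equiv of X, reckoned at its starting level of X, has [G] near 0.0426 M, so its leak is 0.0711, larger than Wednesday's. At that starting leak, 12.4 % of the E units would go to G.J. In the neighbour, X falls to 37.8 % of its charge, G.J reaches 19.4 %, and X.J ends at 74.6 %.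

The numbers were set for the occasion, and the outcome is calculated.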